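**Retrosynthetic overview**
- The route rests on the one ring of the target, the γ-butyrolactone O1–C2–C3–C4–C5, and its trans pair of substituents: the aryl carbinol carbon C7′ on C3 and the arylmethyl carbon on C4, next to an unsubstituted C5 methylene.
- Late simplifications: phenols ⇐ aryl triisopropylsilyl ethers; C5H2 ⇐ C5 menthyl acetal; benzylic CH2 on C4 ⇐ 2-aryl-1,3-dithiane; C7′ carbinol ⇐ aryl ketone by chelation-controlled reduction.
- Key disconnection: the C4–C(dithiane) and C3–C(acyl) bonds are cut together, giving (5R)-5-menthyloxybutenolide, a lithiated vanillin dithiane and a vanillic Weinreb amide.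
- Ring order: the lactone is the only ring of the target and comes from the furan ring of furfural; the key step closes no ring, and the dithiane ring is temporary.
- Building blocks: furfural and (−)-menthol for the butenolide; vanillin for both aryl units.

Key step: step 7

Remark: the lactone is numbered O1, C2 (carbonyl), C3, C4, C5 and the carbinol carbon on C3 is called C7′; Ar = 3-methoxy-4-(triisopropylsilyloxy)phenyl, menthyl = (1R,2S,5R)-2-isopropyl-5-methylcyclohexyl; commercial (−)-menthol is assumed enantiopure, since it is the only source of absolute configuration.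

**Route**

Step 1
Reactants: 1 furfural
Product: 2 5-hydroxyfuran-2(5H)-one (racemic cyclic hemiacetal)
Conditions: O2, rose bengal (cat.), MeOH, visible light, rt
Reagents that add atoms: dioxygen, O=O
Why: Sensitised photo-oxygenation, in which singlet oxygen adds across C2/C5 of the furan in a [4+2] cycloaddition and methanolysis of the endoperoxide expels the formyl carbon as methyl formate, leaving the hydroxybutenolide with no stereocentre to control.

Step 2
Reactants: 2 5-hydroxyfuran-2(5H)-one; 3 (−)-menthol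
Product: 4 (5R)-5-[(1R,2S,5R)-menthyloxy]furan-2(5H)-one
Conditions: p-TsOH·H2O (cat.), toluene, reflux, Dean–Stark; crystallise from hexane, −20 °C; mother liquor re-equilibrated with p-TsOH (cat.) and recrystallised
Reagents that add atoms: none
Why: Acid-catalysed acetalisation of the pseudo-acid gives both C5 epimers, which interconvert under acid, so selective crystallisation of the (5R) epimer with recycling of the mother liquor should set C5 by crystallisation-driven resolution.

Step 3
Reactants: 5 vanillin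
Product: 6 3-methoxy-4-(triisopropylsilyloxy)benzaldehyde
Conditions: TIPSCl, imidazole, DMF, rt
Reagents that add atoms: triisopropylsilyl chloride, CC(C)[Si](Cl)(C(C)C)C(C)C
Why: Standard imidazole-mediated silylation of a phenol, the triisopropylsilyl ether being chosen because it resists ortho-lithiation, silyl migration and dilute hydroxide far better than smaller aryl silyl ethers yet leaves with buffered fluoride.

Step 4
Reactants: 6 3-methoxy-4-(triisopropylsilyloxy)benzaldehyde; 7 propane-1,3-dithiol
Product: 8 2-[3-methoxy-4-(triisopropylsilyloxy)phenyl]-1,3-dithiane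
Conditions: BF3·OEt2 (cat.), CH2Cl2, 0 °C
Reagents that add atoms: none
Why: Lewis-acid-catalysed dithioacetalisation of an aromatic aldehyde gives the Corey–Seebach acyl-anion precursor, and the hindered aryl silyl ether should tolerate catalytic BF3·OEt2 at 0 °C.

Step 5
Reactants: 6 3-methoxy-4-(triisopropylsilyloxy)benzaldehyde
Product: 9 3-methoxy-4-(triisopropylsilyloxy)benzoic acid
Conditions: NaClO2, NaH2PO4, 2-methyl-2-butene, t-BuOH–H2O, rt
Reagents that add atoms: sodium chlorite NaClO2, [Na+].[O-]Cl=O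
Why: Pinnick oxidation takes the aldehyde to the acid under buffered conditions, with 2-methyl-2-butene scavenging hypochlorous acid so that the electron-rich ring is not chlorinated.

Step 6
Reactants: 9 3-methoxy-4-(triisopropylsilyloxy)benzoic acid
Product: 11 N,3-dimethoxy-N-methyl-4-(triisopropylsilyloxy)benzamide, via acyl imidazole 10 (not isolated)
Conditions: CDI, CH2Cl2, rt; then MeNH(OMe)·HCl, rt
Reagents that add atoms: N,O-dimethylhydroxylamine hydrochloride, CNOC.Cl
Why: Carbonyldiimidazole activation followed by acyl substitution with N,O-dimethylhydroxylamine is a standard Weinreb amide synthesis, neutral enough for the silyl ether.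

Step 7
Reactants: 8 2-[3-methoxy-4-(triisopropylsilyloxy)phenyl]-1,3-dithiane; 4 (5R)-5-[(1R,2S,5R)-menthyloxy]furan-2(5H)-one; 11 N,3-dimethoxy-N-methyl-4-(triisopropylsilyloxy)benzamide
Product: 15 (3S,4R,5R)-3-(ArCO)-4-(2-Ar-1,3-dithian-2-yl)-5-menthyloxydihydrofuran-2(3H)-one, via lithiodithiane 12 (not isolated), via lithium enolate 13 (not isolated), via tetrahedral adduct 14 (not isolated)
Conditions: n-BuLi, THF, −78 → −20 °C; 4, −78 °C; 11, −78 → −30 °C; AcOH, −78 °C
Reagents that add atoms: none
Why: n-BuLi removes the dithiane C2–H of 8, the soft aryl-stabilised anion 12 adds in Michael fashion to C4 of butenolide 4 to give lithium enolate 13, and C3 of 13 attacks Weinreb amide 11 to give the chelated hemiaminal alkoxide 14, which releases the ketone only on protonation, so no second acylation can follow. The closest known reaction type is the tandem conjugate addition–enolate trapping of lithiated 2-aryl-1,3-dithianes on 5-alkoxybutenolides (with benzyl halides or aldehydes as third component), combined with the acylation of ester enolates by Weinreb amides. No ring is closed: the lactone ring of 4 is carried through and only the C4–C(dithiane) and C3–C(acyl) bonds are formed. C4 is controlled by the C5 menthyloxy group, which shields one face of the flat butenolide so that the bulky nucleophile enters anti to it (4R), and C3 is controlled by the new C4 dithianyl group, which sends the amide to the opposite face (3S), any cis isomer being corrected by enolisation of the β-dicarbonyl centre. The step needs 1,4- over 1,2-addition, secured by the soft hindered dithiane anion at −78 °C, and C-monoacylation, secured by the lithium enolate and the stable tetrahedral adduct.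

Step 8
Reactants: 15 (3S,4R,5R)-3-(ArCO)-4-(2-Ar-1,3-dithian-2-yl)-5-menthyloxydihydrofuran-2(3H)-one
Product: 16 (3S,4R,5R)-3-[(S)-hydroxy(Ar)methyl]-4-(2-Ar-1,3-dithian-2-yl)-5-menthyloxydihydrofuran-2(3H)-one
Conditions: Zn(BH4)2, Et2O–THF, −20 → 0 °C; aq. NH4Cl
Reagents that add atoms: none
Why: Chelation-controlled reduction of an α-substituted β-keto ester (Nakata–Oishi type), in which zinc bridges the lactone and ketone carbonyls and hydride enters the ketone from the face of the chelate anti to C4, should give the syn C3/C7′ relationship, here (7′S), without reducing the lactone acetal.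

Step 9
Reactants: 16 (3S,4R,5R)-3-[(S)-hydroxy(Ar)methyl]-4-(2-Ar-1,3-dithian-2-yl)-5-menthyloxydihydrofuran-2(3H)-one
Product: 17 (3S,4R,5R)-3-[(S)-hydroxy(Ar)methyl]-4-(ArCH2)-5-menthyloxydihydrofuran-2(3H)-one
Conditions: NiCl2·6H2O, NaBH4, MeOH–THF, 0 °C → rt
Reagents that add atoms: none
Why: Reductive desulfurisation with nickel boride (Ni2B) generated in the flask cleaves both C–S bonds to a methylene and should leave the lactone acetal, the benzylic alcohol and all stereocentres untouched, none of them being at the reacting carbon.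

Step 10
Reactants: 17 (3S,4R,5R)-3-[(S)-hydroxy(Ar)methyl]-4-(ArCH2)-5-menthyloxydihydrofuran-2(3H)-one
Product: 20 (3S,4R)-3-[(S)-hydroxy(Ar)methyl]-4-(ArCH2)dihydrofuran-2(3H)-one, via aldehydo carboxylate 18 (not isolated), via hydroxy carboxylate 19 (not isolated)
Conditions: LiOH, NaBH4, THF–H2O, 0 °C → rt; then 1 M HCl to pH 3, 0 °C → rt
Reagents that add atoms: lithium hydroxide LiOH, [Li+].[OH-] (its oxygen enters the carboxylate of 18 and is statistically retained as the lactone carbonyl oxygen)
Why: Saponification–reduction–lactonisation, in which hydroxide opens the acylal-type lactone, the menthyl hemiacetal collapses to the C5 aldehyde, NaBH4 already present reduces it before C4 can epimerise, and mild acidification closes the only feasible ring (γ-lactone from the C5 hydroxyl, not a β-lactone from C7′–OH) without touching C3, C4 or C7′.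

Step 11
Reactants: 20 (3S,4R)-3-[(S)-hydroxy(Ar)methyl]-4-(ArCH2)dihydrofuran-2(3H)-one
Product: 21 (3S,4R)-3-[(S)-hydroxy(4-hydroxy-3-methoxyphenyl)methyl]-4-(4-hydroxy-3-methoxybenzyl)dihydrofuran-2(3H)-one (target)
Conditions: TBAF, AcOH, THF, 0 °C
Reagents that add atoms: none
Why: Fluoride-induced cleavage of both aryl silyl ethers, buffered with acetic acid so that no free phenoxide or alkoxide can start retro-aldol cleavage or quinone-methide epimerisation at C7′.

**Compound list**
1 | furfural | O=Cc1ccco1 | starting material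
2 | 5-hydroxyfuran-2(5H)-one (racemic hemiacetal) | OC1OC(=O)C=C1 | intermediate
3 | (−)-menthol, (1R,2S,5R)-2-isopropyl-5-methylcyclohexan-1-ol | C[C@@H]1CC[C@H]([C@@H](C1)O)C(C)C | starting material
4 | (5R)-5-[(1R,2S,5R)-2-isopropyl-5-methylcyclohexyloxy]furan-2(5H)-one | O=C1C=C[C@H](O[C@@H]2C[C@H](C)CC[C@H]2C(C)C)O1 | intermediate
5 | vanillin | COc1cc(C=O)ccc1O | starting material
6 | 3-methoxy-4-(triisopropylsilyloxy)benzaldehyde | COc1cc(C=O)ccc1O[Si](C(C)C)(C(C)C)C(C)C | intermediate
7 | propane-1,3-dithiol | SCCCS | starting material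
8 | 2-[3-methoxy-4-(triisopropylsilyloxy)phenyl]-1,3-dithiane | COc1cc(C2SCCCS2)ccc1O[Si](C(C)C)(C(C)C)C(C)C | intermediate
9 | 3-methoxy-4-(triisopropylsilyloxy)benzoic acid | COc1cc(C(=O)O)ccc1O[Si](C(C)C)(C(C)C)C(C)C | intermediate
10 | 1-[3-methoxy-4-(triisopropylsilyloxy)benzoyl]imidazole | COc1cc(C(=O)n2ccnc2)ccc1O[Si](C(C)C)(C(C)C)C(C)C | intermediate
11 | N,3-dimethoxy-N-methyl-4-(triisopropylsilyloxy)benzamide | CON(C)C(=O)c1ccc(O[Si](C(C)C)(C(C)C)C(C)C)c(OC)c1 | intermediate
12 | 2-lithio-2-[3-methoxy-4-(triisopropylsilyloxy)phenyl]-1,3-dithiane | COc1cc(C2([Li])SCCCS2)ccc1O[Si](C(C)C)(C(C)C)C(C)C | intermediate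
13 | lithium enolate of (4R,5R)-4-{2-[3-methoxy-4-(triisopropylsilyloxy)phenyl]-1,3-dithian-2-yl}-5-menthyloxydihydrofuran-2(3H)-one | COc1cc(C2(SCCCS2)[C@H]3[C@H](O[C@@H]4C[C@H](C)CC[C@H]4C(C)C)OC(O[Li])=C3)ccc1O[Si](C(C)C)(C(C)C)C(C)C | intermediate
14 | lithium alkoxide of the N-methoxy-N-methyl hemiaminal at the acyl carbon on C3 of the (3S,4R,5R) lactone (hemiaminal carbon undefined) | COc1cc(C2(SCCCS2)[C@H]3[C@H](O[C@@H]4C[C@H](C)CC[C@H]4C(C)C)OC(=O)[C@@H]3C(O[Li])(N(C)OC)c3ccc(O[Si](C(C)C)(C(C)C)C(C)C)c(OC)c3)ccc1O[Si](C(C)C)(C(C)C)C(C)C | intermediate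
15 | (3S,4R,5R)-3-[3-methoxy-4-(triisopropylsilyloxy)benzoyl]-4-{2-[3-methoxy-4-(triisopropylsilyloxy)phenyl]-1,3-dithian-2-yl}-5-[(1R,2S,5R)-menthyloxy]dihydrofuran-2(3H)-one | COc1cc(C2(SCCCS2)[C@H]3[C@H](O[C@@H]4C[C@H](C)CC[C@H]4C(C)C)OC(=O)[C@@H]3C(=O)c3ccc(O[Si](C(C)C)(C(C)C)C(C)C)c(OC)c3)ccc1O[Si](C(C)C)(C(C)C)C(C)C | intermediate
16 | (3S,4R,5R)-3-{(S)-hydroxy[3-methoxy-4-(triisopropylsilyloxy)phenyl]methyl}-4-{2-[3-methoxy-4-(triisopropylsilyloxy)phenyl]-1,3-dithian-2-yl}-5-[(1R,2S,5R)-menthyloxy]dihydrofuran-2(3H)-one | COc1cc(C2(SCCCS2)[C@H]3[C@H](O[C@@H]4C[C@H](C)CC[C@H]4C(C)C)OC(=O)[C@@H]3[C@H](O)c3ccc(O[Si](C(C)C)(C(C)C)C(C)C)c(OC)c3)ccc1O[Si](C(C)C)(C(C)C)C(C)C | intermediate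
17 | (3S,4R,5R)-3-{(S)-hydroxy[3-methoxy-4-(triisopropylsilyloxy)phenyl]methyl}-4-[3-methoxy-4-(triisopropylsilyloxy)benzyl]-5-[(1R,2S,5R)-menthyloxy]dihydrofuran-2(3H)-one | COc1cc(C[C@H]3[C@H](O[C@@H]4C[C@H](C)CC[C@H]4C(C)C)OC(=O)[C@@H]3[C@H](O)c3ccc(O[Si](C(C)C)(C(C)C)C(C)C)c(OC)c3)ccc1O[Si](C(C)C)(C(C)C)C(C)C | intermediate
18 | lithium (2S,3R)-3-formyl-2-{(S)-hydroxy[3-methoxy-4-(triisopropylsilyloxy)phenyl]methyl}-4-[3-methoxy-4-(triisopropylsilyloxy)phenyl]butanoate | COc1cc(C[C@@H](C=O)[C@H](C(=O)[O-])[C@H](O)c2ccc(O[Si](C(C)C)(C(C)C)C(C)C)c(OC)c2)ccc1O[Si](C(C)C)(C(C)C)C(C)C.[Li+] | intermediate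
19 | lithium (2S,3R)-2-{(S)-hydroxy[3-methoxy-4-(triisopropylsilyloxy)phenyl]methyl}-3-(hydroxymethyl)-4-[3-methoxy-4-(triisopropylsilyloxy)phenyl]butanoate | COc1cc(C[C@@H](CO)[C@H](C(=O)[O-])[C@H](O)c2ccc(O[Si](C(C)C)(C(C)C)C(C)C)c(OC)c2)ccc1O[Si](C(C)C)(C(C)C)C(C)C.[Li+] | intermediate
20 | (3S,4R)-3-{(S)-hydroxy[3-methoxy-4-(triisopropylsilyloxy)phenyl]methyl}-4-[3-methoxy-4-(triisopropylsilyloxy)benzyl]dihydrofuran-2(3H)-one | COc1cc(C[C@H]2COC(=O)[C@@H]2[C@H](O)c2ccc(O[Si](C(C)C)(C(C)C)C(C)C)c(OC)c2)ccc1O[Si](C(C)C)(C(C)C)C(C)C | intermediate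
21 | (3S,4R)-3-[(S)-hydroxy(4-hydroxy-3-methoxyphenyl)methyl]-4-(4-hydroxy-3-methoxybenzyl)dihydrofuran-2(3H)-one | COc1cc(C[C@H]2COC(=O)[C@@H]2[C@H](O)c2ccc(O)c(OC)c2)ccc1O | target

**Step count and risks**

Total step count: 11. Longest linear sequence: 8 steps (vanillin 5 → 6 → 9 → 11 → 15 → 16 → 17 → 20 → 21; steps 3, 5, 6, 7, 8, 9, 10, 11).

Steps most likely to fail:

1. Step 7. The enolate 13 sits next to the fully substituted dithiane carbon and may acylate the electron-rich amide too slowly. On warming, simple protonation to the mono-adduct or retro-Michael loss of the dithiane anion could then take over. The fallback sets out from 8, 4 and 6: enolate 13 is generated as before and trapped at −78 °C with the far more electrophilic aldehyde 6 (tandem Michael–aldol), which should give the C7′-epimeric aldol adducts F1. Both epimers are then oxidised with SO3·pyridine, DMSO and i-Pr2NEt in CH2Cl2 at 0 °C (Parikh–Doering, compatible with the dithiane), and the route is rejoined at 15.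

2. Step 8. Facial selectivity at the ketone could be poor if the zinc chelate between the two carbonyls does not form, for example through competing coordination to a dithiane sulfur or enolisation of the β-dicarbonyl. The fallback replaces substrate control by catalyst control: Noyori transfer hydrogenation of 15 with RuCl(p-cymene)[(S,S)-TsDPEN] in HCO2H–Et3N. Its known sense for aryl alkyl ketones corresponds to the (S) carbinol, and C3 should stay trans through equilibration under the amine. It sets out from 15 and comes back at 16, and makes no compound outside the list (F0).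

3. Step 10. The free β-hydroxy lactone could undergo retro-aldol cleavage or dehydration before hydroxide opens the ring, and the electron-rich benzylic carbinol could ionise during the acidic ring closure. The fallback sets out from 17 and changes both the protection and the closure. The C7′ hydroxyl is capped with TESOTf and 2,6-lutidine in CH2Cl2 at −78 °C to give the C7′ triethylsilyl ether F2. LiOH/NaBH4 then opens and reduces as before, the hydroxy acid is freed with NaH2PO4 buffer and closed under neutral conditions with EDC·HCl and DMAP (cat.) in CH2Cl2 to give the silyl-protected lactone F3. Buffered TBAF/AcOH removes all three silyl groups, and the route comes back at 21.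

Further compounds
F1 | step 7 | (3S,4R,5R)-3-{hydroxy[3-methoxy-4-(triisopropylsilyloxy)phenyl]methyl}-4-{2-[3-methoxy-4-(triisopropylsilyloxy)phenyl]-1,3-dithian-2-yl}-5-[(1R,2S,5R)-menthyloxy]dihydrofuran-2(3H)-one, mixture of C7′ epimers | COc1cc(C2(SCCCS2)[C@H]3[C@H](O[C@@H]4C[C@H](C)CC[C@H]4C(C)C)OC(=O)[C@@H]3C(O)c3ccc(O[Si](C(C)C)(C(C)C)C(C)C)c(OC)c3)ccc1O[Si](C(C)C)(C(C)C)C(C)C
F0 | step 8 | none | none
F2 | step 10 | (3S,4R,5R)-3-{(S)-(triethylsilyloxy)[3-methoxy-4-(triisopropylsilyloxy)phenyl]methyl}-4-[3-methoxy-4-(triisopropylsilyloxy)benzyl]-5-[(1R,2S,5R)-menthyloxy]dihydrofuran-2(3H)-one | COc1cc(C[C@H]3[C@H](O[C@@H]4C[C@H](C)CC[C@H]4C(C)C)OC(=O)[C@@H]3[C@H](O[Si](CC)(CC)CC)c3ccc(O[Si](C(C)C)(C(C)C)C(C)C)c(OC)c3)ccc1O[Si](C(C)C)(C(C)C)C(C)C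
F3 | step 10 | (3S,4R)-3-{(S)-(triethylsilyloxy)[3-methoxy-4-(triisopropylsilyloxy)phenyl]methyl}-4-[3-methoxy-4-(triisopropylsilyloxy)benzyl]dihydrofuran-2(3H)-one | COc1cc(C[C@H]2COC(=O)[C@@H]2[C@H](O[Si](CC)(CC)CC)c2ccc(O[Si](C(C)C)(C(C)C)C(C)C)c(OC)c2)ccc1O[Si](C(C)C)(C(C)C)C(C)C
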